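The runs stem from a simulated flask on assumed constants, and the scatter is random.

If the left-handed and right-handed substrates fall together within the scatter of the readings, I may treat them as one pool and write one balance for it.

| setting | Friday's | Sunday's | Saturday's | flask |
|---|---|---|---|---|
| left-handed substrate | 0.081 M | 0.081 M | 0.16 M | 0.081 M |
| right-handed substrate | 0.081 M | 0.081 M | 0.16 M | 0.081 M |
| reagent | 0.324 M | 0.324 M | 0.324 M | 0.324 M |
| free catalyst | 0.20 mM | 0.31 mM | 0.41 mM | 0.41 mM |
| precatalyst | 2 mM | 2 mM | 2 mM | 2.0 mM |
| remark | run made earlier | run made earlier | run made earlier |  |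
| time |  |  |  | 15 h |

| run | time / h | left-handed substrate / % | right-handed substrate / % |
|---|---|---|---|
| Friday's | 1.00 | 46 | 46 |
| Friday's | 1.50 | 41 | 48 |
| Friday's | 2.50 | 40 | 42 |
| Friday's | 4.00 | 34 | 36 |
| Friday's | 8.00 | 30 | 23 |
| Friday's | 12.0 | 21 | 19 |
| Sunday's | 1.00 | 42 | 47 |
| Sunday's | 1.50 | 37 | 39 |
| Sunday's | 2.50 | 35 | 37 |
| Sunday's | 4.00 | 29 | 31 |
| Sunday's | 8.00 | 19 | 18 |
| Sunday's | 12.0 | 15 | 13 |
| Saturday's | 1.00 | 40 | 45 |
| Saturday's | 3.00 | 29 | 33 |
| Saturday's | 6.00 | 22 | 22 |
| Saturday's | 8.00 | 17 | 19 |
| Saturday's | 12.0 | 18 | 16 |

(scatter of a reading: 2 percentage points)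

- part of the left-handed substrate and right-handed substrate charged together that has reacted at 15 h
- excess of left-handed product over right-handed product in the product at 15 h
- excess of right-handed substrate over left-handed substrate among what is left of the two at 15 h

- free catalyst is single-handed; left-handed substrate and right-handed substrate are mirror images of each other, charged as a racemate, each of them at the stated concentration
- an excess is the difference of the two amounts in percent of their sum
- an excess is below zero if the other one leads

1. In the flask the pool, 162 mM, is the limiting reagent against 0.324 M of reagent. I assume one reagent per substrate, so c(reagent) falls by what the pool loses, and I write the rate as K · c(free catalyst) · c(reagent) · c(pool).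

2. Let f be the fraction of the pool left. In Friday's run, as in the flask, reagent is charged at twice the pool, and integration gives ln[(1 + f)/(2 f)] = K · c(free catalyst) · c(pool charged) · t. Friday's f of 40.0 % at 12.0 h gives a reading, with its scatter, of K = 0.400 L² mol⁻² s⁻¹: the turnover constant, the pool's rate of loss per unit of the product of the three concentrations.

3. First way: the balance with this K gives the flask c = 86.5 % at 15 h.

4. Second way: I hold c(reagent) at its charge, so the decay is pseudo-first-order. The same Friday reading gives 0.106 L mol⁻¹ s⁻¹ as the constant on c(free catalyst) · c(pool), and for the flask c = 90.4 %, which is higher than the balance gives.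

5. Saturday's run tests which way cheats: its reagent, 0.324 M, is close to its pool, 320 mM. At 12.0 h Saturday's readings say 66.0 % has reacted. For Saturday's run the balance gives 69.9 %, the first-order way 84.7 %. The first-order way overshoots that reading further than the balance does, so for the flask I commit to 86.5 %. The pool balance gives neither excess.

6. The forecast gives c = 89 % (83 % to 93 %), eP = −1.9 % and eS = −15 %, and says “Selectivity is small and appears to invert”. The flask gives c = 86.8 %, eP = 22.2 % and eS = 1.75 %.

    reagent + free catalyst + left-handed substrate → free catalyst + left-handed product (k = 0.520 L² mol⁻² s⁻¹)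
    reagent + free catalyst + right-handed substrate → free catalyst + right-handed product (k = 0.300 L² mol⁻² s⁻¹)
    left-handed substrate + racemization catalyst ⇌ right-handed substrate + racemization catalyst, rate k3*[racemization catalyst]*[left-handed substrate] forward; the back reaction follows from the equilibrium constant (k = 0.180 L mol⁻¹ s⁻¹)
    precatalyst → racemization catalyst (k = 2.10 × 10⁻⁵ s⁻¹)

In the neighbouring flask, reagent is charged at 0.081 M, with everything else as in the flask, so reagent is now the smaller charge. The same balance with the same K, 0.400 L² mol⁻² s⁻¹, now has c(pool) and c(reagent) swapped in size. For that neighbour at 15 h it gives c = 33.9 % and 32.3 % of the reagent left. That neighbour gives c = 34.2 %, with 32 % of its reagent left.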